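**Retrosynthetic overview**
1. Target 22 ⇒ polyene oxetanol 20. One bromonium-triggered cascade closes ring A, ring B and a transient six-membered oxonium ring at the oxetane oxygen; the fused oxetanium then ring-expands (4 → 8) to the oxocane while the C14 hydroxyl closes the epoxide.
2. 20 ⇒ triene iodide 11 + vinyl oxetanol 18 (C9–C11 bond, B-alkyl Suzuki–Miyaura coupling).
3. 11 ⇒ bromide 1, acetylide 2 and silyl-protected 4-bromobutyne 6; two Zr-catalysed methylaluminations set both E alkenes.
4. 18 ⇒ oxetanone 17 (CBS reduction sets C14) ⇒ bromoketone 16 ⇒ methyl vinyl ketone 13 + ethyl vinyl ether 12.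
5. Ring order: oxetane (step 7) → ring A → ring B → oxocane with epoxide (all in step 10).

Assumption: atoms are cited with labdane numbering (Br on C3, gem-dimethyl on C4, ether O between C8 and C15, epoxide on C13–C14); the target is 3R,5S,8S,9S,10R,13S,14R.

**Step 1**
Reactants: 1 5-bromo-2-methylpent-2-ene; 2 lithium acetylide–ethylenediamine complex
Product: 3 6-methylhept-5-en-1-yne
Conditions: DMSO, 10 → 23 °C
Reagents that add atoms: none
Why: SN2 alkylation of the acetylide by a primary bromide (acetylide alkylation); no stereocenter is formed.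

**Step 2**
Reactants: 3 6-methylhept-5-en-1-yne
Product: 5 (1E)-1-iodo-2,6-dimethylhepta-1,5-diene, via alkenylalane 4 (not isolated)
Conditions: Me3Al (2 equiv), Cp2ZrCl2 (0.25 equiv), CH2Cl2, 0 → 23 °C; then iodine, THF, −30 → 0 °C
Reagents that add atoms: trimethylaluminium C[Al](C)C; iodine [I][I]
Why: Negishi zirconium-catalysed carboalumination adds Me and Al syn across the terminal alkyne, and iodinolysis with retention gives the E trisubstituted alkenyl iodide.

**Step 3**
Reactants: 5 (1E)-1-iodo-2,6-dimethylhepta-1,5-diene; 6 (4-bromobut-1-yn-1-yl)trimethylsilane (4-bromobut-1-yne carrying a trimethylsilyl protecting group on the alkyne)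
Product: 9 (5E)-6,10-dimethylundeca-5,9-dien-1-yne, via alkylzinc bromide 7 (not isolated), via silyl enyne 8 (not isolated)
Conditions: 6, Zn dust (activated), LiCl, THF, 50 °C; then 5, Pd(PPh3)4 (3 mol %), THF, 23 °C; then K2CO3, MeOH, 23 °C
Reagents that add atoms: none
Why: Negishi sp3–sp2 cross-coupling proceeds with retention of the E alkene geometry, and carbonate/methanol removes the alkynyl silane in the same flask.

**Step 4**
Reactants: 9 (5E)-6,10-dimethylundeca-5,9-dien-1-yne
Product: 11 (1E,5E)-1-iodo-2,6,10-trimethylundeca-1,5,9-triene, via alkenylalane 10 (not isolated)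
Conditions: Me3Al (2 equiv), Cp2ZrCl2 (0.25 equiv), CH2Cl2, 0 → 23 °C; then iodine, THF, −30 → 0 °C
Reagents that add atoms: trimethylaluminium C[Al](C)C; iodine [I][I]
Why: a second Negishi carboalumination/iodinolysis sets the C8=C9 alkene as E (syn addition, retention on iodination).

**Step 5**
Reactants: 12 ethyl vinyl ether; 13 but-3-en-2-one (methyl vinyl ketone)
Product: 15 2-ethoxy-3-methylpenta-1,4-dien-3-ol (racemic), via 1-ethoxyvinyllithium 14 (not isolated)
Conditions: 12, t-BuLi, THF, −78 → 0 °C; then 13, −78 °C; H2O quench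
Reagents that add atoms: none
Why: α-lithiated ethyl vinyl ether is a hard acyl-anion equivalent that adds 1,2 to the enone at −78 °C; the new carbinol carbon (C13) is formed racemic, which is harmless because its configuration is erased in step 10.

**Step 6**
Reactants: 15 2-ethoxy-3-methylpenta-1,4-dien-3-ol
Product: 16 1-bromo-3-hydroxy-3-methylpent-4-en-2-one (racemic)
Conditions: NBS (1.05 equiv), NaHCO3, THF/H2O 4:1, 0 °C
Reagents that add atoms: N-bromosuccinimide O=C1CCC(=O)N1Br; water O
Why: electrophilic bromination of the enol ether (far more nucleophilic than the vinyl group) and hydrolysis of the resulting hemiketal give the bromomethyl ketone.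

**Step 7**
Reactants: 16 1-bromo-3-hydroxy-3-methylpent-4-en-2-one
Product: 17 2-ethenyl-2-methyloxetan-3-one (racemic)
Conditions: NaH (1.1 equiv), THF (0.02 M), 0 → 23 °C
Reagents that add atoms: none
Why: intramolecular Williamson etherification (4-exo-tet) of the tertiary alkoxide on the activated primary bromide, helped by the gem-disubstituted carbon (Thorpe–Ingold effect).

**Step 8**
Reactants: 17 2-ethenyl-2-methyloxetan-3-one
Product: 18 (3R)-2-ethenyl-2-methyloxetan-3-ol (both C2 epimers)
Conditions: (S)-2-methyl-CBS-oxazaborolidine (15 mol %), BH3·SMe2 (0.7 equiv), THF, −40 °C; MeOH quench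
Reagents that add atoms: none
Why: Corey–Bakshi–Shibata reduction distinguishes the quaternary C2 side (large) from the CH2 side (small) and should give the 3R carbinol (labdane C14) in both C2 epimers under catalyst control; both epimers are used, because C2 (labdane C13) is reset in step 10.

**Step 9**
Reactants: 18 (3R)-2-ethenyl-2-methyloxetan-3-ol; 11 (1E,5E)-1-iodo-2,6,10-trimethylundeca-1,5,9-triene
Product: 20 (3R)-2-methyl-2-[(3E,7E)-4,8,12-trimethyltrideca-3,7,11-trien-1-yl]oxetan-3-ol (both C2 epimers), via bis-borane adduct 19 (not isolated)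
Conditions: 18, 9-BBN (2.2 equiv), THF, 0 → 23 °C; then 11, Pd(dppf)Cl2 (5 mol %), AsPh3, Cs2CO3, DMF/H2O, 23 °C
Reagents that add atoms: none
Why: anti-Markovnikov hydroboration of the vinyl group followed by B-alkyl Suzuki–Miyaura coupling joins C11 to C9 with retention of the E alkene; the oxetane and the carbinol centre are untouched.

**Step 10**
Reactants: 20 (3R)-2-methyl-2-[(3E,7E)-4,8,12-trimethyltrideca-3,7,11-trien-1-yl]oxetan-3-ol
Product: 22 (3R,5S,8S,9S,10R,13S,14R)-3-bromo-8,15:13,14-diepoxylabdane (CNP0311742.1), via oxetanium ion 21 (not isolated)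
Conditions: BDSB (Et2SBr·SbCl5Br, 1.1 equiv), 2,6-di-tert-butyl-4-methylpyridine (1.5 equiv), MeNO2, −25 °C, 10 min; aq. Na2SO3/NaHCO3; chromatographic separation of the two diastereomers
Reagents that add atoms: bromodiethylsulfonium bromopentachloroantimonate CC[S+](Br)CC.Cl[Sb-](Cl)(Cl)(Cl)(Cl)Br
Why: Proposed new method: BDSB delivers Br+ to the terminal C3=C4 alkene and the E,E-triene closes ring A and ring B by the usual chair–chair anti additions (equatorial Br at C3, trans ring fusion, axial methyl and equatorial oxygen at C8); the C8 cation is captured through a six-membered transition state by the basic oxetane oxygen to give the fused six/four-membered oxonium ion 21, whose strained tertiary C13–O bond ionises so that this oxygen remains on C8 and C15 as the oxocane oxygen (4 → 8 ring expansion) while the neighbouring C14 hydroxyl collapses on C13 to the cis epoxide (C14 is untouched and stays R, cis closure makes C13 S, both C13 epimers of 20 converge) and the hindered pyridine takes the proton; the closest known reactions are BDSB polyene cyclisations terminated by oxygen nucleophiles, halonium-triggered ring expansions of cyclic ethers through bicyclic oxonium ions, and SN1-type opening of 2,2-disubstituted oxetanes at the tertiary carbon; the bromonium forms on both alkene faces, so 22 is formed about 1:1 with the diastereomer of opposite decalin configuration, and because C14 is fixed by step 8 this is a separable diastereomer, so 22 is isolated as a single enantiomer.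

**Compound list**
1 | 5-bromo-2-methylpent-2-ene | CC(C)=CCCBr | starting material
2 | lithium acetylide–ethylenediamine complex | [Li]C#C.NCCN | starting material
3 | 6-methylhept-5-en-1-yne | CC(C)=CCCC#C | intermediate
4 | dimethyl[(1E)-2,6-dimethylhepta-1,5-dien-1-yl]alane | CC(C)=CCC/C(C)=C/[Al](C)C | intermediate
5 | (1E)-1-iodo-2,6-dimethylhepta-1,5-diene | CC(C)=CCC/C(C)=C/I | intermediate
6 | (4-bromobut-1-yn-1-yl)trimethylsilane | C[Si](C)(C)C#CCCBr | starting material
7 | [4-(trimethylsilyl)but-3-yn-1-yl]zinc bromide | C[Si](C)(C)C#CCC[Zn]Br | intermediate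
8 | trimethyl[(5E)-6,10-dimethylundeca-5,9-dien-1-yn-1-yl]silane | CC(C)=CCC/C(C)=C/CCC#C[Si](C)(C)C | intermediate
9 | (5E)-6,10-dimethylundeca-5,9-dien-1-yne | CC(C)=CCC/C(C)=C/CCC#C | intermediate
10 | dimethyl[(1E,5E)-2,6,10-trimethylundeca-1,5,9-trien-1-yl]alane | CC(C)=CCC/C(C)=C/CC/C(C)=C/[Al](C)C | intermediate
11 | (1E,5E)-1-iodo-2,6,10-trimethylundeca-1,5,9-triene | CC(C)=CCC/C(C)=C/CC/C(C)=C/I | intermediate
12 | ethyl vinyl ether | C=COCC | starting material
13 | but-3-en-2-one | CC(=O)C=C | starting material
14 | 1-ethoxyvinyllithium | [Li]C(=C)OCC | intermediate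
15 | 2-ethoxy-3-methylpenta-1,4-dien-3-ol (racemic) | C=CC(C)(O)C(=C)OCC | intermediate
16 | 1-bromo-3-hydroxy-3-methylpent-4-en-2-one (racemic) | C=CC(C)(O)C(=O)CBr | intermediate
17 | 2-ethenyl-2-methyloxetan-3-one (racemic) | C=CC1(C)OCC1=O | intermediate
18 | (3R)-2-ethenyl-2-methyloxetan-3-ol (both C2 epimers) | C=CC1(C)OC[C@H]1O | intermediate
19 | 9-{[(3R)-2-[2-(9-borabicyclo[3.3.1]nonan-9-yl)ethyl]-2-methyloxetan-3-yl]oxy}-9-borabicyclo[3.3.1]nonane | CC1(CCB2C3CCCC2CCC3)OC[C@H]1OB1C2CCCC1CCC2 | intermediate
20 | (3R)-2-methyl-2-[(3E,7E)-4,8,12-trimethyltrideca-3,7,11-trien-1-yl]oxetan-3-ol (both C2 epimers) | CC(C)=CCC/C(C)=C/CC/C(C)=C/CCC1(C)OC[C@H]1O | intermediate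
21 | (3R,5S,8S,9S,10R,14R)-3-bromo-14-hydroxylabdane oxonium ion with one oxygen bonded to C8, C13 and C15 (fused oxane/oxetane), bromopentachloroantimonate salt | CC1(C)[C@H](Br)CC[C@]2(C)[C@@H]1CC[C@]1(C)[O+]3C[C@@H](O)C3(C)CC[C@@H]21.Cl[Sb-](Cl)(Cl)(Cl)(Cl)Br | intermediate
22 | (3R,5S,8S,9S,10R,13S,14R)-3-bromo-8,15:13,14-diepoxylabdane (CNP0311742.1) | CC1(C)[C@H](Br)CC[C@]2(C)[C@@H]1CC[C@]1(C)OC[C@H]3O[C@@]3(C)CC[C@@H]21 | target

**Step count**
Total: 10 steps (steps 1–4 and 5–8 run in parallel). Longest linear sequence: 6 steps (1 → 2 → 3 → 4 → 9 → 10, or 5 → 6 → 7 → 8 → 9 → 10).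

**Three steps most likely to fail**

Step 10 (the proposed cascade). Risks:
- halide attack on C15 of oxonium 21;
- 1,2-hydride shift of the C13 cation to a C14 ketone;
- proton loss from the C8 cation before the oxetane traps it;
- no control of the bromonium face, so at most half of the cyclised material is 22.

The fallback uses known chemistry and closes the oxocane by olefin metathesis instead. It sets out from triene iodide 11 and comes back at target 22. 2-Methyl-2-vinyl-1,3-dioxolane (C=CC1(C)OCCO1) is hydroborated with 9-BBN to the B-alkyl borane F1, which is coupled with 11 (Pd(dppf)Cl2, Cs2CO3) to the farnesylacetone ketal F2. Aqueous HCl frees (5E,9E)-farnesylacetone F3. BDSB in MeNO2 at −25 °C, with the ketone oxygen as terminating nucleophile (as in the acid cyclisation of farnesylacetone to sclareol oxide), gives the racemic bromo enol ether F4. PPTS in wet acetone opens it to the hydroxy ketone F5, and the 3R,5S,8S,9S,10R antipode is taken by preparative chiral SFC. Ph3P=CH2 gives the isopropenyl alcohol F6, and KH/allyl bromide gives the allyl ether F7. Ring-closing metathesis with the second-generation Grubbs catalyst gives the oxocene F8. Epoxidation with dimethyldioxirane gives 22, which is separated from its 13,14-bisepimer.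

Step 7 (oxetanone closure). Risks: the ring closes next to a carbonyl, so enolisation of the bromomethyl ketone and intermolecular alkylation compete, and 17 is volatile and base-sensitive. The fallback masks the carbonyl during ring closure. It sets out from 15 and comes back at 17. NBS in MeOH converts 15 into the bromo mixed ketal F9. NaH in THF closes the oxetane ketal F10, in the manner of the standard ketal route to oxetan-3-one. Montmorillonite K10 in wet CH2Cl2 releases 17.

Step 8 (CBS reduction). Risks: the strained ketone is reduced quickly by free borane, which erodes the ee, and the large/small differentiation is only moderate. The fallback is a resolution. It sets out from 17 and comes back at 18. NaBH4 gives the racemic oxetanol F11. Amano lipase PS with vinyl acetate should acylate the 3R alcohols to the acetate F12 (Kazlauskas rule; configuration checked by Mosher analysis). K2CO3/MeOH returns 18. The unreacted 3S alcohol is oxidised back to 17 with Dess–Martin periodinane.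

**Further compounds**
F1 | step 10 | 9-[2-(2-methyl-1,3-dioxolan-2-yl)ethyl]-9-borabicyclo[3.3.1]nonane | CC1(CCB2C3CCCC2CCC3)OCCO1
F2 | step 10 | 2-methyl-2-[(3E,7E)-4,8,12-trimethyltrideca-3,7,11-trien-1-yl]-1,3-dioxolane | CC(C)=CCC/C(C)=C/CC/C(C)=C/CCC1(C)OCCO1
F3 | step 10 | (5E,9E)-6,10,14-trimethylpentadeca-5,9,13-trien-2-one | CC(C)=CCC/C(C)=C/CC/C(C)=C/CCC(C)=O
F4 | step 10 | (3R,5S,8S,9S,10R)-3-bromo-8,13-epoxy-14,15-dinorlabd-12-ene (formed as racemate) | CC1(C)[C@H](Br)CC[C@]2(C)[C@@H]1CC[C@]1(C)OC(C)=CC[C@@H]21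
F5 | step 10 | (3R,5S,8S,9S,10R)-3-bromo-8-hydroxy-14,15-dinorlabdan-13-one | CC1(C)[C@H](Br)CC[C@]2(C)[C@@H]1CC[C@](C)(O)[C@H]2CCC(C)=O
F6 | step 10 | (3R,5S,8S,9S,10R)-3-bromo-14,15-dinorlabd-13(16)-en-8-ol | CC1(C)[C@H](Br)CC[C@]2(C)[C@@H]1CC[C@](C)(O)[C@H]2CCC(C)=C
F7 | step 10 | (3R,5S,8S,9S,10R)-8-(allyloxy)-3-bromo-14,15-dinorlabd-13(16)-ene | CC1(C)[C@H](Br)CC[C@]2(C)[C@@H]1CC[C@](C)(OCC=C)[C@H]2CCC(C)=C
F8 | step 10 | (3R,5S,8S,9S,10R,13Z)-3-bromo-8,15-epoxylabd-13-ene | CC1(C)[C@H](Br)CC[C@]2(C)[C@@H]1CC[C@]1(C)OC/C=C(C)\CC[C@@H]21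
F9 | step 7 | 1-bromo-2-ethoxy-2-methoxy-3-methylpent-4-en-3-ol | C=CC(C)(O)C(OC)(OCC)CBr
F10 | step 7 | 2-ethenyl-3-ethoxy-3-methoxy-2-methyloxetane | C=CC1(C)OCC1(OC)OCC
F11 | step 8 | 2-ethenyl-2-methyloxetan-3-ol (racemic) | C=CC1(C)OCC1O
F12 | step 8 | (3R)-2-ethenyl-2-methyloxetan-3-yl acetate | C=CC1(C)OC[C@H]1OC(C)=O
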